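Assumption: compounds 1, 2 and 5 are bought as such, and the sense of induction of Rh2(S-PTTL)4 (S catalyst gives 2R) is recalled from close single-ring analogues and is confirmed on the first run, the R catalyst being equally available.

**Retrosynthetic overview**
1. Target 13 comes from the benzyl-protected trans,trans-triester 11 by one LiAlH4 reduction of three esters and a final hydrogenolysis; 11 comes from the cis,cis-triester 10 by C3/C3' epimerisation.
2. Both dihydrobenzofuran rings (the C2–C3 and C2'–C3' bonds) are cut at once: 10 comes from the acyclic bis(aryldiazoacetate) 8 by a twofold enantioselective Rh(II)-carbene insertion into two ArO–CH2–Ar bonds.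
3. Ring order: both rings close in the same flask (either may close first, via 9); the catalyst sets C2 and C2', thermodynamics then set C3 and C3'.
4. 8 comes from the bis(aryl iodide) 7 by a twofold Pd-catalysed coupling with ethyl diazoacetate.
5. 7 comes from two Mitsunobu etherifications joining 5-iodovanillin 1, O-benzylvanillyl alcohol 2 and iodinated ethyl dihydroferulate 6.

**Route**

Step 1
Reactants: 1 5-iodovanillin; 2 4-(benzyloxy)-3-methoxybenzyl alcohol
Product: 3 4-{[4-(benzyloxy)-3-methoxybenzyl]oxy}-3-iodo-5-methoxybenzaldehyde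
Conditions: PPh3, DIAD, THF, 0 °C to rt
Reagents that add atoms: none
Why: Mitsunobu etherification; the acidic, aldehyde-activated phenol of 1 is an ideal pronucleophile and the primary p-alkoxybenzylic alcohol 2 is readily activated; no stereocentre is formed.

Step 2
Reactants: 3 4-{[4-(benzyloxy)-3-methoxybenzyl]oxy}-3-iodo-5-methoxybenzaldehyde
Product: 4 (4-{[4-(benzyloxy)-3-methoxybenzyl]oxy}-3-iodo-5-methoxyphenyl)methanol
Conditions: NaBH4, THF/EtOH, 0 °C
Reagents that add atoms: none
Why: Borohydride reduction of the aryl aldehyde; the aryl iodide and both benzyl ethers are inert.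

Step 3
Reactants: 5 ethyl 3-(4-hydroxy-3-methoxyphenyl)propanoate (ethyl dihydroferulate)
Product: 6 ethyl 3-(4-hydroxy-3-iodo-5-methoxyphenyl)propanoate
Conditions: NIS (1.05 equiv), TsOH·H2O (10 mol %), MeCN, 0 °C to rt
Reagents that add atoms: N-iodosuccinimide, O=C1CCC(=O)N1I
Why: Electrophilic aromatic iodination; with the para position blocked, the free OH (the strongest donor) directs iodine to its open ortho position, as in the iodination of vanillin.

Step 4
Reactants: 4 (4-{[4-(benzyloxy)-3-methoxybenzyl]oxy}-3-iodo-5-methoxyphenyl)methanol; 6 ethyl 3-(4-hydroxy-3-iodo-5-methoxyphenyl)propanoate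
Product: 7 bis(aryl iodide) diether, ethyl 3-{4-[(4-{[4-(benzyloxy)-3-methoxybenzyl]oxy}-3-iodo-5-methoxybenzyl)oxy]-3-iodo-5-methoxyphenyl}propanoate
Conditions: PPh3, DIAD, THF/toluene, 0 °C to rt
Reagents that add atoms: none
Why: Second Mitsunobu etherification; the o-iodophenol 6 is acidic enough, the p-alkoxybenzylic alcohol 4 is displaced easily, and the ester is untouched under these neutral conditions.

Step 5
Reactants: 7 bis(aryl iodide) diether
Product: 8 bis(aryldiazoacetate), ethyl 3-{4-[(4-{[4-(benzyloxy)-3-methoxybenzyl]oxy}-3-(1-diazo-2-ethoxy-2-oxoethyl)-5-methoxybenzyl)oxy]-3-(1-diazo-2-ethoxy-2-oxoethyl)-5-methoxyphenyl}propanoate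
Conditions: ethyl diazoacetate (5 equiv), Pd(PPh3)4 (10 mol %), Ag2CO3 (1.0 equiv), Et3N, toluene, rt, dark
Reagents that add atoms: ethyl diazoacetate, CCOC(=O)C=[N+]=[N-]
Why: Pd-catalysed cross-coupling of aryl iodides with an acceptor diazo compound (oxidative addition, silver-assisted iodide abstraction, C-palladation of the deprotonated diazoacetate, reductive elimination with the diazo group retained), used twice on one substrate; it is placed after both Mitsunobu steps because PPh3 would attack a diazo ester.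

Step 6
Reactants: 8 bis(aryldiazoacetate)
Product: 10 cis,cis-bis(dihydrobenzofuran) triester (2R,3S,2'R,3'S), via mono-cyclised diazo triester 9 (not isolated)
Conditions: Rh2(S-PTTL)4 (2 mol %), toluene, −78 to −40 °C, slow addition of 8 at high dilution
Reagents that add atoms: none
Why: Proposed new method: each Rh(II) aryl(ester)carbene inserts by a concerted, hydride-transfer-like 1,5-C–H insertion into the neighbouring ArO–CH2–Ar' bond (the only C–H bonds either carbene can reach, both α-oxygen and p-alkoxybenzylic activated), so the two five-membered rings close independently in one flask through 9; the phthaloyl-tert-leucinate pocket sets C2 and C2' as R and gives the kinetic cis esters, and two independent catalyst-controlled events raise the ee of the major diastereomer (Horeau amplification) at the cost of a minor diastereomer to be removed; the closest known reaction type is the single enantioselective intramolecular Rh(II)-carbene C–H insertion of 2-(benzyloxy)aryl diazoacetates to cis-2-aryl-2,3-dihydrobenzofuran-3-carboxylates.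

Step 7
Reactants: 10 cis,cis-bis(dihydrobenzofuran) triester
Product: 11 trans,trans-bis(dihydrobenzofuran) triester (2R,3R,2'R,3'R)
Conditions: NaOEt (0.3 equiv), EtOH/THF, 0 °C to rt
Reagents that add atoms: none
Why: Thermodynamic epimerisation through the ester enolates inverts only C3 and C3' to the trans arrangement; C2 and C2' carry no acidic hydrogen, and ring opening would be a stereoelectronically disfavoured retro-5-endo-trig β-elimination; ethoxide in ethanol keeps all three esters as ethyl esters.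

Step 8
Reactants: 11 trans,trans-bis(dihydrobenzofuran) triester
Product: 12 O-benzyl triol, {(2R,3S)-2-[4-(benzyloxy)-3-methoxyphenyl]-5-[(2R,3S)-3-(hydroxymethyl)-5-(3-hydroxypropyl)-7-methoxy-2,3-dihydrobenzofuran-2-yl]-7-methoxy-2,3-dihydrobenzofuran-3-yl}methanol
Conditions: LiAlH4, THF, 0 °C; Rochelle salt work-up
Reagents that add atoms: none
Why: Hydride reduction of all three esters in one operation gives the two hydroxymethyl groups and the 3-hydroxypropyl chain; reduction is faster than enolisation, so the trans centres are kept (the descriptor at C3 changes from R to S only through CIP priorities).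

Step 9
Reactants: 12 O-benzyl triol
Product: 13 target CNP0599161.1
Conditions: H2 (1 atm), 10 % Pd/C, EtOAc/EtOH, rt
Reagents that add atoms: none
Why: Catalytic hydrogenolysis cleaves the acyclic benzyl aryl ether much faster than the cyclic benzylic C2–O bonds under neutral conditions, and the neutral medium avoids the base-induced quinone-methide opening that a free p-hydroxyphenyl at C2 would allow.

**Compound list**

1 | 5-iodovanillin (4-hydroxy-3-iodo-5-methoxybenzaldehyde) | COc1cc(C=O)cc(I)c1O | starting material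
2 | 4-(benzyloxy)-3-methoxybenzyl alcohol | COc1cc(CO)ccc1OCc1ccccc1 | starting material
3 | 4-{[4-(benzyloxy)-3-methoxybenzyl]oxy}-3-iodo-5-methoxybenzaldehyde | COc1cc(C=O)cc(I)c1OCc1ccc(OCc2ccccc2)c(OC)c1 | intermediate
4 | (4-{[4-(benzyloxy)-3-methoxybenzyl]oxy}-3-iodo-5-methoxyphenyl)methanol | COc1cc(CO)cc(I)c1OCc1ccc(OCc2ccccc2)c(OC)c1 | intermediate
5 | ethyl 3-(4-hydroxy-3-methoxyphenyl)propanoate | CCOC(=O)CCc1ccc(O)c(OC)c1 | starting material
6 | ethyl 3-(4-hydroxy-3-iodo-5-methoxyphenyl)propanoate | CCOC(=O)CCc1cc(I)c(O)c(OC)c1 | intermediate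
7 | ethyl 3-{4-[(4-{[4-(benzyloxy)-3-methoxybenzyl]oxy}-3-iodo-5-methoxybenzyl)oxy]-3-iodo-5-methoxyphenyl}propanoate | CCOC(=O)CCc1cc(I)c(OCc2cc(I)c(OCc3ccc(OCc4ccccc4)c(OC)c3)c(OC)c2)c(OC)c1 | intermediate
8 | ethyl 3-{4-[(4-{[4-(benzyloxy)-3-methoxybenzyl]oxy}-3-(1-diazo-2-ethoxy-2-oxoethyl)-5-methoxybenzyl)oxy]-3-(1-diazo-2-ethoxy-2-oxoethyl)-5-methoxyphenyl}propanoate | CCOC(=O)CCc1cc(C(=[N+]=[N-])C(=O)OCC)c(OCc2cc(C(=[N+]=[N-])C(=O)OCC)c(OCc3ccc(OCc4ccccc4)c(OC)c3)c(OC)c2)c(OC)c1 | intermediate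
9 | ethyl (2R,3S)-2-[4-(benzyloxy)-3-methoxyphenyl]-5-{[2-(1-diazo-2-ethoxy-2-oxoethyl)-4-(3-ethoxy-3-oxopropyl)-6-methoxyphenoxy]methyl}-7-methoxy-2,3-dihydrobenzofuran-3-carboxylate (cis; the isomer with the other ring closed first is equally possible and leads to the same 10) | COc1cc([C@@H]2Oc3c(OC)cc(COc4c(OC)cc(CCC(=O)OCC)cc4C(=[N+]=[N-])C(=O)OCC)cc3[C@@H]2C(=O)OCC)ccc1OCc1ccccc1 | intermediate
10 | ethyl (2R,3S)-2-[4-(benzyloxy)-3-methoxyphenyl]-5-[(2R,3S)-3-(ethoxycarbonyl)-5-(3-ethoxy-3-oxopropyl)-7-methoxy-2,3-dihydrobenzofuran-2-yl]-7-methoxy-2,3-dihydrobenzofuran-3-carboxylate (cis,cis) | COc1cc([C@@H]2Oc3c(OC)cc([C@@H]4Oc5c(OC)cc(CCC(=O)OCC)cc5[C@@H]4C(=O)OCC)cc3[C@@H]2C(=O)OCC)ccc1OCc1ccccc1 | intermediate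
11 | ethyl (2R,3R)-2-[4-(benzyloxy)-3-methoxyphenyl]-5-[(2R,3R)-3-(ethoxycarbonyl)-5-(3-ethoxy-3-oxopropyl)-7-methoxy-2,3-dihydrobenzofuran-2-yl]-7-methoxy-2,3-dihydrobenzofuran-3-carboxylate (trans,trans) | COc1cc([C@@H]2Oc3c(OC)cc([C@@H]4Oc5c(OC)cc(CCC(=O)OCC)cc5[C@H]4C(=O)OCC)cc3[C@H]2C(=O)OCC)ccc1OCc1ccccc1 | intermediate
12 | {(2R,3S)-2-[4-(benzyloxy)-3-methoxyphenyl]-5-[(2R,3S)-3-(hydroxymethyl)-5-(3-hydroxypropyl)-7-methoxy-2,3-dihydrobenzofuran-2-yl]-7-methoxy-2,3-dihydrobenzofuran-3-yl}methanol | COc1cc([C@@H]2Oc3c(OC)cc([C@@H]4Oc5c(OC)cc(CCCO)cc5[C@H]4CO)cc3[C@H]2CO)ccc1OCc1ccccc1 | intermediate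
13 | 4-{(2R,3S)-3-(hydroxymethyl)-5-[(2R,3S)-3-(hydroxymethyl)-5-(3-hydroxypropyl)-7-methoxy-2,3-dihydrobenzofuran-2-yl]-7-methoxy-2,3-dihydrobenzofuran-2-yl}-2-methoxyphenol | COc1cc([C@@H]2Oc3c(OC)cc([C@@H]4Oc5c(OC)cc(CCCO)cc5[C@H]4CO)cc3[C@H]2CO)ccc1O | target

**Totals**

Total step count: 9. Longest linear sequence: 8 (steps 1, 2, 4, 5, 6, 7, 8, 9 from 5-iodovanillin).

**Three steps most likely to fail**

Step 6 (twofold asymmetric C–H insertion). The risks are bimolecular carbene chemistry (azine or carbene-dimer formation) competing with the second ring closure, lower selectivity at one of the two sites, and the unverified sense of induction. The fallback makes the rings one at a time; it sets out from 3 and comes back to the route at 9. Aldehyde 3 is coupled with ethyl diazoacetate under the step 5 conditions to give the diazo aldehyde ethyl 2-(2-{[4-(benzyloxy)-3-methoxybenzyl]oxy}-5-formyl-3-methoxyphenyl)-2-diazoacetate F2. A single Rh2(S-PTTL)4 insertion then gives the cis-dihydrobenzofuran aldehyde F3, on which ee and absolute configuration can be measured and upgraded. NaBH4 gives the benzylic alcohol F4, Mitsunobu etherification with 6 gives the aryl iodide F5, and a second Pd/Ag coupling with ethyl diazoacetate gives 9, now isolated. The second half of step 6 then closes 9 to 10 with the same catalyst.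

Step 5 (twofold Pd coupling with ethyl diazoacetate on electron-rich, ortho-alkoxy aryl iodides). The risks are slow oxidative addition or transmetalation and incomplete second coupling. The fallback sets out from 7 and comes back at 8. A twofold Pd-catalysed Negishi-type α-arylation of 7 with the Reformatsky reagent BrZnCH2CO2Et (Pd2(dba)3/XPhos, THF, 60 °C) gives the bis(arylacetate) triester F1. Regitz diazo transfer with p-ABSA and DBU in MeCN then gives 8; only the two aryl-acetate CH2 groups are acidic enough to react, the propanoate CH2 is not.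

Step 7 (ester-level epimerisation). The risks are incomplete equilibration and base-induced damage. The fallback moves the epimerisation to the aldehyde oxidation level, where a weak amine base is enough; it sets out from 10 and comes back at 12. LiAlH4 reduces 10 to the cis,cis-triol F6. Dess–Martin oxidation gives the cis,cis-trialdehyde F7, which is not stored. Catalytic Et3N in CH2Cl2 equilibrates the α-aryl aldehydes to the trans,trans-trialdehyde F8, and NaBH4 gives 12.

**Further compounds**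

F1 | step 5 | ethyl 3-{4-[(4-{[4-(benzyloxy)-3-methoxybenzyl]oxy}-3-(2-ethoxy-2-oxoethyl)-5-methoxybenzyl)oxy]-3-(2-ethoxy-2-oxoethyl)-5-methoxyphenyl}propanoate | CCOC(=O)CCc1cc(CC(=O)OCC)c(OCc2cc(CC(=O)OCC)c(OCc3ccc(OCc4ccccc4)c(OC)c3)c(OC)c2)c(OC)c1
F2 | step 6 | ethyl 2-(2-{[4-(benzyloxy)-3-methoxybenzyl]oxy}-5-formyl-3-methoxyphenyl)-2-diazoacetate | COc1cc(C=O)cc(C(=[N+]=[N-])C(=O)OCC)c1OCc1ccc(OCc2ccccc2)c(OC)c1
F3 | step 6 | ethyl (2R,3S)-2-[4-(benzyloxy)-3-methoxyphenyl]-5-formyl-7-methoxy-2,3-dihydrobenzofuran-3-carboxylate (cis) | COc1cc([C@@H]2Oc3c(OC)cc(C=O)cc3[C@@H]2C(=O)OCC)ccc1OCc1ccccc1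
F4 | step 6 | ethyl (2R,3S)-2-[4-(benzyloxy)-3-methoxyphenyl]-5-(hydroxymethyl)-7-methoxy-2,3-dihydrobenzofuran-3-carboxylate (cis) | COc1cc([C@@H]2Oc3c(OC)cc(CO)cc3[C@@H]2C(=O)OCC)ccc1OCc1ccccc1
F5 | step 6 | ethyl (2R,3S)-2-[4-(benzyloxy)-3-methoxyphenyl]-5-{[4-(3-ethoxy-3-oxopropyl)-2-iodo-6-methoxyphenoxy]methyl}-7-methoxy-2,3-dihydrobenzofuran-3-carboxylate (cis) | COc1cc([C@@H]2Oc3c(OC)cc(COc4c(OC)cc(CCC(=O)OCC)cc4I)cc3[C@@H]2C(=O)OCC)ccc1OCc1ccccc1
F6 | step 7 | {(2R,3R)-2-[4-(benzyloxy)-3-methoxyphenyl]-5-[(2R,3R)-3-(hydroxymethyl)-5-(3-hydroxypropyl)-7-methoxy-2,3-dihydrobenzofuran-2-yl]-7-methoxy-2,3-dihydrobenzofuran-3-yl}methanol (cis,cis) | COc1cc([C@@H]2Oc3c(OC)cc([C@@H]4Oc5c(OC)cc(CCCO)cc5[C@@H]4CO)cc3[C@@H]2CO)ccc1OCc1ccccc1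
F7 | step 7 | (2R,3S)-2-[4-(benzyloxy)-3-methoxyphenyl]-5-[(2R,3S)-3-formyl-7-methoxy-5-(3-oxopropyl)-2,3-dihydrobenzofuran-2-yl]-7-methoxy-2,3-dihydrobenzofuran-3-carbaldehyde (cis,cis) | COc1cc([C@@H]2Oc3c(OC)cc([C@@H]4Oc5c(OC)cc(CCC=O)cc5[C@@H]4C=O)cc3[C@@H]2C=O)ccc1OCc1ccccc1
F8 | step 7 | (2R,3R)-2-[4-(benzyloxy)-3-methoxyphenyl]-5-[(2R,3R)-3-formyl-7-methoxy-5-(3-oxopropyl)-2,3-dihydrobenzofuran-2-yl]-7-methoxy-2,3-dihydrobenzofuran-3-carbaldehyde (trans,trans) | COc1cc([C@@H]2Oc3c(OC)cc([C@@H]4Oc5c(OC)cc(CCC=O)cc5[C@H]4C=O)cc3[C@H]2C=O)ccc1OCc1ccccc1
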